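Assumption: compounds 1, 9, 19 and 22 are treated as catalogue compounds (19 is otherwise two routine steps from propane-1,3-diol: monosilylation, then oxidation), and an α-branched triisopropylsiloxyalkyne is taken to behave in the benzannulation as simple alkyl-substituted ones do.

Atom numbers below are those of the target: oxolane O1–C5, dihydrobenzofuran O1–C7a.

## Structural features

The target is built from a 2,3,4-trisubstituted oxolane (C2 3-hydroxy-4-methoxyphenyl, C3 CH2OH, C4 CH2) and a 2-aryl-3-hydroxymethyl-4-methoxy-2,3-dihydrobenzofuran (C2 4-hydroxy-3-methoxyphenyl), joined by one methylene from oxolane C4 to benzofuran C6. The oxolane has three contiguous stereocentres, C2 (R), C3 (S) and C4 (S), with C2/C3 trans and C3/C4 cis; the dihydrofuran has two, C2 (S) and C3 (R), trans. The two sets are separated by the CH2–arene link and cannot control each other. Both C2 atoms are p-oxygenated benzylic ethers: acid ionises them (epimerisation, or Friedel–Crafts capture of the oxolane C2 cation by the electron-rich central arene to give a tetralin), and both are open to hydrogenolysis. The real difficulty is the central benzene ring, a 1,2,3,5-tetrasubstituted resorcinol core whose two oxygens end up different (O1 at C7a, OMe at C4) and which must be joined to two separately made, enantiopure halves. The key step uses exactly this ring: C3a, which carries the C3 side chain, lies between the oxygenated carbons C4 and C7a, and C6 with the oxolanylmethyl group is meta to both oxygens, the pattern that a vinylketene–ynol ether benzannulation delivers. Because C6 is para to C3a, the two oxygens are interchanged by rotation about the C3–C3a bond; either can close the dihydrofuran, so their differentiation only decides which one is methylated.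

## Logic of the disconnections

39 to 38: the two aryl O–CH2Ph bonds are cut last. Benzyl is the phenol mask that survives dichloroketene, organolithiums, fluoride and heat. The forward hydrogenolysis must stop at the aryl benzyl ethers, so 38 carries no alkyl benzyl ether; both primary alcohols are already free.

38 to 37 to 36: the C4 O–CH3 bond and the three O–Si bonds are cut. The C4 oxygen comes out of the annulation silylated, and fluoride releases it together with the two primary alcohols. The forward methylation must then be selective for the one phenol over two primary alcohols.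

36 to 35 to 34: the O1–C2 bond of the dihydrofuran is cut. This opens the heterocycle to a 1,2-diarylpropane-1,3-diol unit whose two stereocentres are aldol-derived. The forward closure must invert C2 (syn precursor to trans ring). The C3 CH2O group must stay protected, because a free primary alcohol could close a competing five-membered ring, and the benzylic silyl ether must be removed selectively.

34 to 18 + 29: the arene bonds C7a–C3a and C4–C5 are cut; the C7–C7a bond is also broken and remade in the cascade. This is the largest simplification: two halves of similar size, the central ring made and not bought, and its oxygens differentiated automatically as OH and OSi. The forward step needs both partners to survive 80–110 °C and needs one regiochemistry only.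

29 to 27 to 26 to 25 to 24: the C(sp)–O bond is cut, then the terminal alkyne carbon, back to the carboxyl oxidation level. Siloxyalkynes come from terminal alkynes through ynolates, and the alkyne from an aldehyde by one-carbon homologation. The forward steps must not enolise the α-branched aldehyde and must silylate the ynolate on oxygen.

24 to 23 to 21 + 22, and 21 to 19 + 2: the Cα–Cβ aldol bond (future benzofuran C3–C2) is cut. One auxiliary-controlled step sets both stereocentres and reduces the fragment to an aryl aldehyde and a three-carbon acid. The forward aldol must be syn with (2R,3R) absolute sense.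

18 to 17 to 14 + 15: the two ring bonds made by ketene–alkyne cycloaddition (C1–C2 and C3–C4 of the cyclobutenone) and the two C–Cl bonds are cut. This is the standard entry to 3-substituted cyclobutenones. The forward step needs a free terminal alkyne and tolerance of ZnCl2.

14 to 13 to 12 to 11: the oxolane O1–C2 bond is cut (with two protecting-group changes), exposing a 1,4-diol with a benzylic carbinol. The acid-mediated closure is thereby placed before the central arene exists. The forward step must give the 2,3-trans ring from either carbinol epimer.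

11 to 10 to 8 + 9: the oxolane C2–C3 bond is cut as an aldol bond; the CH2OH carbon and C5 come from a lactone. This separates the aryl aldehyde from a small chiral lactone. The forward aldol must add trans to the C4 substituent, and the alkyne must be capped.

8 to 6 to 4 + 5, and 4 to 1 + 2: the oxolane C3–C4 bond is cut as an enolate alkylation. The auxiliary sets C4, the only stereocentre of the oxolane half that is not relayed. The forward step needs high facial selectivity and a tert-butyl ester that survives LiBH4.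

## Other disconnections considered

Alternative 1: The oxolane C4–CH2 bond and the C2–C3 bond are cut together. In the forward step the lithiated dithiane A3 adds to the β-carbon of the menthyloxybutenolide A2 anti to the acetal substituent, and the lactone enolate is trapped by 9 to give A1.
- In favour: three components, two C–C bonds and two stereocentres in one flask, against three steps (2–4) in the chosen plan for the same lactone stage; on this count the alternative is the better one. The chiral controller is an inexpensive part of the ring.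
- Against: A3 presupposes the complete dihydrobenzofuran aldehyde, so the resorcinol ring with differentiated oxygens must be obtained by other means. A2 must come from (+)-menthol, the less accessible enantiomer. A1 still needs desulfurisation (Raney Ni next to four benzylic C–O bonds), reduction of lactone and acetal, and an acid-mediated oxolane closure through the benzylic cation. That closure would then run with the electron-rich benzofuran arene already attached, where tetralin formation competes.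
- Comparison: structurally both plans reach the oxolane through a trans-disubstituted lactone and a cationic ring closure. Mechanistically the alternative is anionic (conjugate addition, aldol) and the chosen plan pericyclic at the joining stage. The alternative is shorter up to the lactone and longer afterwards. The chosen plan performs the cationic closure (step 6) before any nucleophilic arene is present.

Alternative 2: The dihydrofuran C2–C3 bond is cut. In the forward step the diazo ester A5 is decomposed by Rh2(PTTL)4 (the enantiomer that delivers the drawn configuration, chosen by trial) to a carbenoid that inserts into the benzylic ether C–H bond, giving the cis ester A6, which NaOMe in the same flask would epimerise at C3 to the trans ester A4.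
- In favour: absolute configuration from a catalyst and not from a stoichiometric auxiliary, both stereocentres from one step, and a trans relation that is thermodynamic. In stereochemical economy this is better than the aldol–Mitsunobu pair of the chosen plan, and it avoids activating an ionisable benzylic carbinol. The bromide of A4 is a ready coupling handle.
- Against: the arene of A5 is a 4-bromo-2,6-dioxygenated phenylacetate whose oxygens must be told apart by classical arene chemistry. The doubly ortho-substituted diazo ester is hindered, and its ortho-methoxy group can divert the carbenoid through an oxonium ylide. Methoxide on a β-aryloxy ester can open the ring by retro-oxa-Michael reaction. The C6–CH2 bond remains to be made by an sp2–sp3 cross-coupling with a metalated oxolane half, which adds steps and a second fragment synthesis.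
- Comparison: the alternative solves only the dihydrofuran and leaves arene differentiation and fragment union open. The chosen plan solves both in step 18 but pays with five steps afterwards. In step count to the dihydrobenzofuran core alone the two are about equal.

Alternative 3: The oxolane C3–C4 bond and the CH2–aryl bond are cut. In the forward step NiBr2 with terpyridine would turn the secondary iodide A8 into a C3 radical that closes 5-exo onto the allyl ether, and the resulting primary radical would be arylated by the arylzinc bromide A9 to give A7.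
- In favour: the most convergent plan, with ring formation and fragment union in one operation. A7 is two deprotections from 39, against five steps after the union in the chosen plan; in endgame length the alternative is clearly better. A chair-like 5-exo transition state should place the C2 aryl trans to C3 and the new CH2 cis to the C3 substituent, which is the required pattern. The conditions are neutral.
- Against: the C3/C4 relation rests on substrate control alone and is rarely complete in such cyclisations. Arylation of the uncyclised secondary radical competes. A9 must come from a bromide of the A4 type, so the arene problem of alternative 2 returns. A8 needs a stereodefined benzylic allyl ether.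
- Comparison: the alternative is superior in convergence and in the number of steps after coupling, and equal in mildness. The chosen plan is superior in that all five stereocentres are set by auxiliary control or stereospecific substitution, and in that it constructs the arene instead of presupposing it.

Key step: step 18

## Route

Step 1
Reactants: 1 5-(trimethylsilyl)pent-4-ynoic acid; 2 (4R)-4-benzyl-1,3-oxazolidin-2-one
Product: 4 (4R)-4-benzyl-3-[5-(trimethylsilyl)pent-4-ynoyl]-1,3-oxazolidin-2-one, via mixed anhydride 3 (not isolated)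
Conditions: PivCl, Et3N, THF, −20 °C; then 2, LiCl, −20 °C → rt
Reagents that add atoms: none
Why: N-acylation of the LiCl-activated oxazolidinone by the mixed pivalic anhydride; the hindered pivaloyl carbonyl is not attacked and the C-silylated alkyne is inert.

Step 2
Reactants: 4 (4R)-4-benzyl-3-[5-(trimethylsilyl)pent-4-ynoyl]-1,3-oxazolidin-2-one; 5 tert-butyl 2-bromoacetate
Product: 6 tert-butyl (3S)-3-{[(4R)-4-benzyl-2-oxo-1,3-oxazolidin-3-yl]carbonyl}-6-(trimethylsilyl)hex-5-ynoate
Conditions: NaN(SiMe3)2, THF, −78 °C; then 5, −78 → −40 °C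
Reagents that add atoms: none
Why: Evans asymmetric alkylation: the chelated (Z)-sodium enolate of 4 is alkylated by the reactive α-bromo ester on the face remote from the auxiliary benzyl group, which sets the future oxolane C4 as (S).

Step 3
Reactants: 6 tert-butyl (3S)-3-{[(4R)-4-benzyl-2-oxo-1,3-oxazolidin-3-yl]carbonyl}-6-(trimethylsilyl)hex-5-ynoate
Product: 8 (4S)-4-[3-(trimethylsilyl)prop-2-yn-1-yl]oxolan-2-one, via hydroxy ester 7 (not isolated)
Conditions: LiBH4, MeOH (1 equiv), THF, 0 °C; work-up; then CF3CO2H, CH2Cl2, rt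
Reagents that add atoms: none
Why: Reductive removal of the auxiliary: LiBH4 reduces the activated imide carbonyl to the primary alcohol and spares the tert-butyl ester; acid then cleaves that ester and closes the γ-lactone. The stereocentre is β to the new carbonyl and cannot epimerise.

Step 4
Reactants: 8 (4S)-4-[3-(trimethylsilyl)prop-2-yn-1-yl]oxolan-2-one; 9 3-(benzyloxy)-4-methoxybenzaldehyde
Product: 10 (3R,4S)-3-{[3-(benzyloxy)-4-methoxyphenyl](hydroxy)methyl}-4-[3-(trimethylsilyl)prop-2-yn-1-yl]oxolan-2-one (both carbinol epimers)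
Conditions: LiN(SiMe3)2, THF, −78 °C; then 9; AcOH quench at −78 °C
Reagents that add atoms: none
Why: Lactone enolate aldol addition: the aldehyde approaches trans to the C4 substituent, fixing the future oxolane C3; the carbinol configuration is left open because step 6 erases it. The silyl cap prevents acetylide formation and addition.

Step 5
Reactants: 10 (3R,4S)-3-{[3-(benzyloxy)-4-methoxyphenyl](hydroxy)methyl}-4-[3-(trimethylsilyl)prop-2-yn-1-yl]oxolan-2-one
Product: 11 (2S,3S)-2-{[3-(benzyloxy)-4-methoxyphenyl](hydroxy)methyl}-3-[3-(trimethylsilyl)prop-2-yn-1-yl]butane-1,4-diol (both carbinol epimers)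
Conditions: LiAlH4, THF, 0 °C; aq. KNaC4H4O6 work-up
Reagents that add atoms: none
Why: Hydride reduction of the lactone to the 1,4-diol at 0 °C, where retro-aldol cleavage of the alkoxide is slow; the silylalkyne and the benzyl ether are not reduced.

Step 6
Reactants: 11 (2S,3S)-2-{[3-(benzyloxy)-4-methoxyphenyl](hydroxy)methyl}-3-[3-(trimethylsilyl)prop-2-yn-1-yl]butane-1,4-diol
Product: 12 {(2R,3S,4S)-2-[3-(benzyloxy)-4-methoxyphenyl]-4-[3-(trimethylsilyl)prop-2-yn-1-yl]oxolan-3-yl}methanol
Conditions: (+)-camphor-10-sulfonic acid (10 mol%), CH2Cl2, 0 °C → rt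
Reagents that add atoms: none
Why: Acid-catalysed cyclodehydration (SN1, 5-exo): the p-methoxybenzylic alcohol ionises and is captured by the C4 hydroxyl, the only one that can form a five-membered ring. The aryl group should settle trans to the C3 hydroxymethyl group kinetically and, since the benzylic C–O bond re-ionises under the acid, also thermodynamically, so both carbinol epimers converge on (2R). No nucleophilic arene is yet present to intercept the cation.

Step 7
Reactants: 12 {(2R,3S,4S)-2-[3-(benzyloxy)-4-methoxyphenyl]-4-[3-(trimethylsilyl)prop-2-yn-1-yl]oxolan-3-yl}methanol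
Product: 13 {(2R,3S,4S)-2-[3-(benzyloxy)-4-methoxyphenyl]-4-(prop-2-yn-1-yl)oxolan-3-yl}methanol
Conditions: K2CO3, MeOH, rt
Reagents that add atoms: none
Why: Base-mediated protodesilylation of the alkynylsilane frees the terminal alkyne needed for the ketene cycloaddition; nothing else in 12 is base-labile.

Step 8
Reactants: 13 {(2R,3S,4S)-2-[3-(benzyloxy)-4-methoxyphenyl]-4-(prop-2-yn-1-yl)oxolan-3-yl}methanol
Product: 14 tert-butyl({(2R,3S,4S)-2-[3-(benzyloxy)-4-methoxyphenyl]-4-(prop-2-yn-1-yl)oxolan-3-yl}methoxy)diphenylsilane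
Conditions: TBDPSCl, imidazole, CH2Cl2, rt
Reagents that add atoms: tert-butyl(chloro)diphenylsilane CC(C)(C)[Si](Cl)(c1ccccc1)c1ccccc1
Why: Standard silylation of the primary alcohol. The silyl ether tolerates zinc, acetic acid, heat and buffered HF, and is later removed by fluoride, so no alkyl benzyl ether has to be hydrogenolysed beside benzylic ring C–O bonds.

Step 9
Reactants: 14 tert-butyl({(2R,3S,4S)-2-[3-(benzyloxy)-4-methoxyphenyl]-4-(prop-2-yn-1-yl)oxolan-3-yl}methoxy)diphenylsilane; 15 trichloroacetyl chloride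
Product: 17 3-{[(3S,4S,5R)-5-[3-(benzyloxy)-4-methoxyphenyl]-4-{[(tert-butyldiphenylsilyl)oxy]methyl}oxolan-3-yl]methyl}-4,4-dichlorocyclobut-2-en-1-one, via dichloroketene 16 (not isolated)
Conditions: Zn(Cu), Et2O–DME, rt, slow addition of 15
Reagents that add atoms: none
Why: [2+2] cycloaddition of dichloroketene, made by zinc dehalogenation of 15, to the terminal alkyne; the ketene carbonyl carbon bonds to the unsubstituted alkyne carbon, giving the 3-substituted ring. DME binds the ZnCl2 formed, so the benzylic oxolane ether does not meet a strong Lewis acid.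

Step 10
Reactants: 17 3-{[(3S,4S,5R)-5-[3-(benzyloxy)-4-methoxyphenyl]-4-{[(tert-butyldiphenylsilyl)oxy]methyl}oxolan-3-yl]methyl}-4,4-dichlorocyclobut-2-en-1-one
Product: 18 3-{[(3S,4S,5R)-5-[3-(benzyloxy)-4-methoxyphenyl]-4-{[(tert-butyldiphenylsilyl)oxy]methyl}oxolan-3-yl]methyl}cyclobut-2-en-1-one
Conditions: Zn dust, AcOH, TMEDA, EtOH, 0 °C → rt
Reagents that add atoms: none
Why: Reductive dechlorination α to the ketone by zinc in buffered acetic acid, the usual second stage of the dichloroketene route to cyclobutenones; silyl and benzyl ethers are stable.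

Step 11
Reactants: 19 3-[(tert-butyldiphenylsilyl)oxy]propanoic acid; 2 (4R)-4-benzyl-1,3-oxazolidin-2-one
Product: 21 (4R)-4-benzyl-3-{3-[(tert-butyldiphenylsilyl)oxy]propanoyl}-1,3-oxazolidin-2-one, via mixed anhydride 20 (not isolated)
Conditions: PivCl, Et3N, THF, −20 °C; then 2, LiCl, −20 °C → rt
Reagents that add atoms: none
Why: Same N-acylation through a mixed pivalic anhydride as in step 1; the silyl ether is unaffected.

Step 12
Reactants: 21 (4R)-4-benzyl-3-{3-[(tert-butyldiphenylsilyl)oxy]propanoyl}-1,3-oxazolidin-2-one; 22 4-(benzyloxy)-3-methoxybenzaldehyde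
Product: 23 (4R)-4-benzyl-3-[(2R,3R)-3-[4-(benzyloxy)-3-methoxyphenyl]-2-{[(tert-butyldiphenylsilyl)oxy]methyl}-3-hydroxypropanoyl]-1,3-oxazolidin-2-one
Conditions: Bu2BOTf, iPr2NEt, CH2Cl2, 0 °C; then 22, −78 → 0 °C; pH 7 buffer, MeOH, H2O2, 0 °C
Reagents that add atoms: none
Why: Evans syn-aldol: the (Z)-boron enolate of 21 reacts through a closed chair (Zimmerman–Traxler) transition state on the face opposite the auxiliary benzyl group, setting (2R) and (3R), the future benzofuran C3 and, before inversion, C2. Oxidative work-up cleaves the boron aldolate.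

Step 13
Reactants: 23 (4R)-4-benzyl-3-[(2R,3R)-3-[4-(benzyloxy)-3-methoxyphenyl]-2-{[(tert-butyldiphenylsilyl)oxy]methyl}-3-hydroxypropanoyl]-1,3-oxazolidin-2-one
Product: 24 (4R)-4-benzyl-3-[(2R,3R)-3-[4-(benzyloxy)-3-methoxyphenyl]-2-{[(tert-butyldiphenylsilyl)oxy]methyl}-3-[(triethylsilyl)oxy]propanoyl]-1,3-oxazolidin-2-one
Conditions: TESOTf, 2,6-lutidine, CH2Cl2, −78 °C
Reagents that add atoms: triethylsilyl trifluoromethanesulfonate CC[Si](CC)(CC)OS(=O)(=O)C(F)(F)F
Why: Silylation of the hindered benzylic alcohol with the silyl triflate at low temperature; the triethylsilyl ether blocks retro-aldol cleavage and can later be removed in the presence of the bulkier silyl ethers.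

Step 14
Reactants: 24 (4R)-4-benzyl-3-[(2R,3R)-3-[4-(benzyloxy)-3-methoxyphenyl]-2-{[(tert-butyldiphenylsilyl)oxy]methyl}-3-[(triethylsilyl)oxy]propanoyl]-1,3-oxazolidin-2-one
Product: 25 (2R,3R)-3-[4-(benzyloxy)-3-methoxyphenyl]-2-{[(tert-butyldiphenylsilyl)oxy]methyl}-3-[(triethylsilyl)oxy]propan-1-ol
Conditions: LiBH4, MeOH (1 equiv), THF, 0 °C
Reagents that add atoms: none
Why: Reductive cleavage of the auxiliary by hydride addition to the exocyclic imide carbonyl; the α-stereocentre is not enolised and the silyl ethers are stable.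

Step 15
Reactants: 25 (2R,3R)-3-[4-(benzyloxy)-3-methoxyphenyl]-2-{[(tert-butyldiphenylsilyl)oxy]methyl}-3-[(triethylsilyl)oxy]propan-1-ol
Product: 26 (2R,3R)-3-[4-(benzyloxy)-3-methoxyphenyl]-2-{[(tert-butyldiphenylsilyl)oxy]methyl}-3-[(triethylsilyl)oxy]propanal
Conditions: Dess–Martin periodinane, NaHCO3, CH2Cl2, 0 °C → rt; used crude
Reagents that add atoms: none
Why: Dess–Martin oxidation under bicarbonate buffer gives the α-branched aldehyde under near-neutral conditions that should not epimerise it.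

Step 16
Reactants: 26 (2R,3R)-3-[4-(benzyloxy)-3-methoxyphenyl]-2-{[(tert-butyldiphenylsilyl)oxy]methyl}-3-[(triethylsilyl)oxy]propanal
Product: 27 tert-butyl{[(2R,3R)-3-[4-(benzyloxy)-3-methoxyphenyl]-2-ethynyl-3-[(triethylsilyl)oxy]propyl]oxy}diphenylsilane
Conditions: dimethyl (1-diazo-2-oxopropyl)phosphonate, K2CO3, MeOH, 0 °C → rt
Reagents that add atoms: dimethyl (1-diazo-2-oxopropyl)phosphonate COP(=O)(OC)C(=[N+]=[N-])C(C)=O
Why: Ohira–Bestmann alkynylation: methoxide releases the diazomethylphosphonate anion, which adds to the aldehyde; loss of phosphate and N2 gives an alkylidene carbene that rearranges by 1,2-hydride shift to the terminal alkyne. At 0 °C addition should outpace enolisation, so the α-stereocentre is kept.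

Step 17
Reactants: 27 tert-butyl{[(2R,3R)-3-[4-(benzyloxy)-3-methoxyphenyl]-2-ethynyl-3-[(triethylsilyl)oxy]propyl]oxy}diphenylsilane
Product: 29 {[(3R,4R)-4-[4-(benzyloxy)-3-methoxyphenyl]-3-{[(tert-butyldiphenylsilyl)oxy]methyl}-4-[(triethylsilyl)oxy]but-1-yn-1-yl]oxy}tri(propan-2-yl)silane, via lithium ynolate 28 (not isolated)
Conditions: n-BuLi, THF, −78 °C; LiOOtBu (from t-BuOOH and LiN(SiMe3)2), −78 → 0 °C; TIPSOTf, −78 → 0 °C
Reagents that add atoms: tert-butyl hydroperoxide CC(C)(C)OO; triisopropylsilyl trifluoromethanesulfonate CC(C)[Si](OS(=O)(=O)C(F)(F)F)(C(C)C)C(C)C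
Why: Oxygen transfer from lithium tert-butyl peroxide to the lithiated alkyne gives the ynolate, and the bulky silyl triflate silylates it on oxygen; this is the established route from terminal alkynes to triisopropylsiloxyalkynes. Neither stereocentre is acidified under these conditions.

Step 18
Reactants: 18 3-{[(3S,4S,5R)-5-[3-(benzyloxy)-4-methoxyphenyl]-4-{[(tert-butyldiphenylsilyl)oxy]methyl}oxolan-3-yl]methyl}cyclobut-2-en-1-one; 29 {[(3R,4R)-4-[4-(benzyloxy)-3-methoxyphenyl]-3-{[(tert-butyldiphenylsilyl)oxy]methyl}-4-[(triethylsilyl)oxy]but-1-yn-1-yl]oxy}tri(propan-2-yl)silane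
Product: 34 2-[(1R,2R)-1-[4-(benzyloxy)-3-methoxyphenyl]-3-[(tert-butyldiphenylsilyl)oxy]-1-[(triethylsilyl)oxy]propan-2-yl]-5-{[(3S,4S,5R)-5-[3-(benzyloxy)-4-methoxyphenyl]-4-{[(tert-butyldiphenylsilyl)oxy]methyl}oxolan-3-yl]methyl}-3-{[tri(propan-2-yl)silyl]oxy}phenol, via vinylketene 30 (not isolated), via vinylcyclobutenone 31 (not isolated), via dienylketene 32 (not isolated), via cyclohexadienone 33 (not isolated)
Conditions: 29 (1.2 equiv), toluene (0.5 M), 80 °C, then 110 °C
Reagents that add atoms: none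
Why: At 80 °C 18 opens by reversible 4π electrocyclic ring opening to vinylketene 30. 30 adds [2+2] to the electron-rich triple bond of 29, the ketene carbonyl carbon bonding to the nucleophilic, carbon-substituted alkyne carbon, to give 31. 4π opening of 31 gives dienylketene 32, whose thermal disrotatory 6π electrocyclisation closes the six-membered ring to 33; tautomerisation gives phenol 34. The closest known reaction is the Danheiser benzannulation of 3-alkylcyclobutenones with triisopropylsiloxyalkynes to resorcinol monosilyl ethers. The net result is two new bonds, C7a–C3a and C4–C5, while C7–C7a (the old C1–C4 bond of 18) is broken and remade. No stereocentre is created, since the sp3 centre of 31 is lost on aromatisation, and the five existing ones never sit next to a carbonyl or a cation in a neutral, aprotic medium. Only regiochemistry is required, and the polarisation of the siloxyalkyne secures it: the side chain ends between OH and OSi and the oxolanylmethyl group para to it. A small excess of 29 limits acylation of the product phenol by 30.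

Step 19
Reactants: 34 2-[(1R,2R)-1-[4-(benzyloxy)-3-methoxyphenyl]-3-[(tert-butyldiphenylsilyl)oxy]-1-[(triethylsilyl)oxy]propan-2-yl]-5-{[(3S,4S,5R)-5-[3-(benzyloxy)-4-methoxyphenyl]-4-{[(tert-butyldiphenylsilyl)oxy]methyl}oxolan-3-yl]methyl}-3-{[tri(propan-2-yl)silyl]oxy}phenol
Product: 35 2-[(1R,2R)-1-[4-(benzyloxy)-3-methoxyphenyl]-3-[(tert-butyldiphenylsilyl)oxy]-1-hydroxypropan-2-yl]-5-{[(3S,4S,5R)-5-[3-(benzyloxy)-4-methoxyphenyl]-4-{[(tert-butyldiphenylsilyl)oxy]methyl}oxolan-3-yl]methyl}-3-{[tri(propan-2-yl)silyl]oxy}phenol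
Conditions: HF·pyridine, pyridine, THF, 0 °C
Reagents that add atoms: none
Why: Selective desilylation: under buffered HF the secondary triethylsilyl ether cleaves far faster than the primary tert-butyldiphenylsilyl ethers and the hindered aryl silyl ether, and the pyridine buffer avoids ionising either benzylic C–O bond. Partial loss of the aryl silyl group would be harmless, because both phenolic oxygens flank C3a equivalently.

Step 20
Reactants: 35 2-[(1R,2R)-1-[4-(benzyloxy)-3-methoxyphenyl]-3-[(tert-butyldiphenylsilyl)oxy]-1-hydroxypropan-2-yl]-5-{[(3S,4S,5R)-5-[3-(benzyloxy)-4-methoxyphenyl]-4-{[(tert-butyldiphenylsilyl)oxy]methyl}oxolan-3-yl]methyl}-3-{[tri(propan-2-yl)silyl]oxy}phenol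
Product: 36 tert-butyl{[(2S,3R)-2-[4-(benzyloxy)-3-methoxyphenyl]-6-{[(3S,4S,5R)-5-[3-(benzyloxy)-4-methoxyphenyl]-4-{[(tert-butyldiphenylsilyl)oxy]methyl}oxolan-3-yl]methyl}-4-{[tri(propan-2-yl)silyl]oxy}-2,3-dihydro-1-benzofuran-3-yl]methoxy}diphenylsilane
Conditions: PPh3, DIAD, THF, 0 °C → rt
Reagents that add atoms: none
Why: Intramolecular Mitsunobu etherification (5-exo-tet): the benzylic alcohol is activated as its oxyphosphonium ion and displaced by the neighbouring phenoxide with inversion, turning the syn-aldol (1R) centre into (2S) and giving the trans ring. If the activated p-alkoxybenzylic centre partly ionises, closure still favours the trans isomer, so both pathways lead to 36.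

Step 21
Reactants: 36 tert-butyl{[(2S,3R)-2-[4-(benzyloxy)-3-methoxyphenyl]-6-{[(3S,4S,5R)-5-[3-(benzyloxy)-4-methoxyphenyl]-4-{[(tert-butyldiphenylsilyl)oxy]methyl}oxolan-3-yl]methyl}-4-{[tri(propan-2-yl)silyl]oxy}-2,3-dihydro-1-benzofuran-3-yl]methoxy}diphenylsilane
Product: 37 (2S,3R)-2-[4-(benzyloxy)-3-methoxyphenyl]-6-{[(3S,4S,5R)-5-[3-(benzyloxy)-4-methoxyphenyl]-4-(hydroxymethyl)oxolan-3-yl]methyl}-3-(hydroxymethyl)-2,3-dihydro-1-benzofuran-4-ol
Conditions: Bu4NF, THF, 0 °C → rt; aq. NH4Cl
Reagents that add atoms: none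
Why: Fluoride-mediated desilylation cleaves all three remaining silyl ethers (the aryl one fastest), giving the C4 phenol and both primary alcohols; benzyl ethers and both cyclic ethers are inert to fluoride.

Step 22
Reactants: 37 (2S,3R)-2-[4-(benzyloxy)-3-methoxyphenyl]-6-{[(3S,4S,5R)-5-[3-(benzyloxy)-4-methoxyphenyl]-4-(hydroxymethyl)oxolan-3-yl]methyl}-3-(hydroxymethyl)-2,3-dihydro-1-benzofuran-4-ol
Product: 38 [(2S,3R)-2-[4-(benzyloxy)-3-methoxyphenyl]-6-{[(3S,4S,5R)-5-[3-(benzyloxy)-4-methoxyphenyl]-4-(hydroxymethyl)oxolan-3-yl]methyl}-4-methoxy-2,3-dihydro-1-benzofuran-3-yl]methanol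
Conditions: MeI, K2CO3, acetone, rt → 40 °C
Reagents that add atoms: iodomethane CI
Why: Williamson methylation: carbonate deprotonates only the phenol (pKa about 10), so O-methylation occurs at C4 alone and the primary alcohols stay free.

Step 23
Reactants: 38 [(2S,3R)-2-[4-(benzyloxy)-3-methoxyphenyl]-6-{[(3S,4S,5R)-5-[3-(benzyloxy)-4-methoxyphenyl]-4-(hydroxymethyl)oxolan-3-yl]methyl}-4-methoxy-2,3-dihydro-1-benzofuran-3-yl]methanol
Product: 39 [(2S,3R)-2-(4-hydroxy-3-methoxyphenyl)-6-{[(3S,4S,5R)-5-(3-hydroxy-4-methoxyphenyl)-4-(hydroxymethyl)oxolan-3-yl]methyl}-4-methoxy-2,3-dihydro-1-benzofuran-3-yl]methanol (CNP0242386.1)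
Conditions: H2 (1 atm), 10% Pd/C, EtOAc, rt; stopped at two equivalents of H2
Reagents that add atoms: none
Why: Catalytic hydrogenolysis of the two aryl benzyl ethers, which cleave far more readily than dialkyl or alkyl aryl benzylic ethers; a neutral aprotic solvent and stopping at the calculated uptake should keep both benzylic ring C–O bonds intact.

## Compound list

1 | 5-(trimethylsilyl)pent-4-ynoic acid | C[Si](C)(C)C#CCCC(=O)O | starting material
2 | (4R)-4-benzyl-1,3-oxazolidin-2-one | O=C1N[C@H](Cc2ccccc2)CO1 | starting material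
3 | 2,2-dimethylpropanoic 5-(trimethylsilyl)pent-4-ynoic anhydride | C[Si](C)(C)C#CCCC(=O)OC(=O)C(C)(C)C | intermediate (not isolated)
4 | (4R)-4-benzyl-3-[5-(trimethylsilyl)pent-4-ynoyl]-1,3-oxazolidin-2-one | O=C1OC[C@@H](Cc2ccccc2)N1C(=O)CCC#C[Si](C)(C)C | intermediate
5 | tert-butyl 2-bromoacetate | CC(C)(C)OC(=O)CBr | starting material
6 | tert-butyl (3S)-3-{[(4R)-4-benzyl-2-oxo-1,3-oxazolidin-3-yl]carbonyl}-6-(trimethylsilyl)hex-5-ynoate | O=C1OC[C@@H](Cc2ccccc2)N1C(=O)[C@@H](CC#C[Si](C)(C)C)CC(=O)OC(C)(C)C | intermediate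
7 | tert-butyl (3S)-3-(hydroxymethyl)-6-(trimethylsilyl)hex-5-ynoate | OC[C@@H](CC#C[Si](C)(C)C)CC(=O)OC(C)(C)C | intermediate (not isolated)
8 | (4S)-4-[3-(trimethylsilyl)prop-2-yn-1-yl]oxolan-2-one | O=C1C[C@H](CC#C[Si](C)(C)C)CO1 | intermediate
9 | 3-(benzyloxy)-4-methoxybenzaldehyde | COc1ccc(C=O)cc1OCc1ccccc1 | starting material
10 | (3R,4S)-3-{[3-(benzyloxy)-4-methoxyphenyl](hydroxy)methyl}-4-[3-(trimethylsilyl)prop-2-yn-1-yl]oxolan-2-one, both carbinol epimers | O=C1OC[C@@H](CC#C[Si](C)(C)C)[C@@H]1C(O)c1ccc(OC)c(OCc2ccccc2)c1 | intermediate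
11 | (2S,3S)-2-{[3-(benzyloxy)-4-methoxyphenyl](hydroxy)methyl}-3-[3-(trimethylsilyl)prop-2-yn-1-yl]butane-1,4-diol, both carbinol epimers | OC[C@@H](CC#C[Si](C)(C)C)[C@@H](CO)C(O)c1ccc(OC)c(OCc2ccccc2)c1 | intermediate
12 | {(2R,3S,4S)-2-[3-(benzyloxy)-4-methoxyphenyl]-4-[3-(trimethylsilyl)prop-2-yn-1-yl]oxolan-3-yl}methanol | COc1ccc([C@@H]2OC[C@@H](CC#C[Si](C)(C)C)[C@H]2CO)cc1OCc1ccccc1 | intermediate
13 | {(2R,3S,4S)-2-[3-(benzyloxy)-4-methoxyphenyl]-4-(prop-2-yn-1-yl)oxolan-3-yl}methanol | COc1ccc([C@@H]2OC[C@@H](CC#C)[C@H]2CO)cc1OCc1ccccc1 | intermediate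
14 | tert-butyl({(2R,3S,4S)-2-[3-(benzyloxy)-4-methoxyphenyl]-4-(prop-2-yn-1-yl)oxolan-3-yl}methoxy)diphenylsilane | COc1ccc([C@@H]2OC[C@@H](CC#C)[C@H]2CO[Si](c2ccccc2)(c2ccccc2)C(C)(C)C)cc1OCc1ccccc1 | intermediate
15 | trichloroacetyl chloride | ClC(=O)C(Cl)(Cl)Cl | starting material
16 | dichloroketene | ClC(Cl)=C=O | intermediate (not isolated)
17 | 3-{[(3S,4S,5R)-5-[3-(benzyloxy)-4-methoxyphenyl]-4-{[(tert-butyldiphenylsilyl)oxy]methyl}oxolan-3-yl]methyl}-4,4-dichlorocyclobut-2-en-1-one | COc1ccc([C@@H]2OC[C@@H](CC3=CC(=O)C3(Cl)Cl)[C@H]2CO[Si](c2ccccc2)(c2ccccc2)C(C)(C)C)cc1OCc1ccccc1 | intermediate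
18 | 3-{[(3S,4S,5R)-5-[3-(benzyloxy)-4-methoxyphenyl]-4-{[(tert-butyldiphenylsilyl)oxy]methyl}oxolan-3-yl]methyl}cyclobut-2-en-1-one | COc1ccc([C@@H]2OC[C@@H](CC3=CC(=O)C3)[C@H]2CO[Si](c2ccccc2)(c2ccccc2)C(C)(C)C)cc1OCc1ccccc1 | intermediate
19 | 3-[(tert-butyldiphenylsilyl)oxy]propanoic acid | OC(=O)CCO[Si](c1ccccc1)(c1ccccc1)C(C)(C)C | starting material
20 | 3-[(tert-butyldiphenylsilyl)oxy]propanoic 2,2-dimethylpropanoic anhydride | CC(C)(C)C(=O)OC(=O)CCO[Si](c1ccccc1)(c1ccccc1)C(C)(C)C | intermediate (not isolated)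
21 | (4R)-4-benzyl-3-{3-[(tert-butyldiphenylsilyl)oxy]propanoyl}-1,3-oxazolidin-2-one | O=C1OC[C@@H](Cc2ccccc2)N1C(=O)CCO[Si](c1ccccc1)(c1ccccc1)C(C)(C)C | intermediate
22 | 4-(benzyloxy)-3-methoxybenzaldehyde | COc1cc(C=O)ccc1OCc1ccccc1 | starting material
23 | (4R)-4-benzyl-3-[(2R,3R)-3-[4-(benzyloxy)-3-methoxyphenyl]-2-{[(tert-butyldiphenylsilyl)oxy]methyl}-3-hydroxypropanoyl]-1,3-oxazolidin-2-one | O=C1OC[C@@H](Cc2ccccc2)N1C(=O)[C@H](CO[Si](c1ccccc1)(c1ccccc1)C(C)(C)C)[C@@H](O)c1ccc(OCc2ccccc2)c(OC)c1 | intermediate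
24 | (4R)-4-benzyl-3-[(2R,3R)-3-[4-(benzyloxy)-3-methoxyphenyl]-2-{[(tert-butyldiphenylsilyl)oxy]methyl}-3-[(triethylsilyl)oxy]propanoyl]-1,3-oxazolidin-2-one | O=C1OC[C@@H](Cc2ccccc2)N1C(=O)[C@H](CO[Si](c1ccccc1)(c1ccccc1)C(C)(C)C)[C@@H](O[Si](CC)(CC)CC)c1ccc(OCc2ccccc2)c(OC)c1 | intermediate
25 | (2R,3R)-3-[4-(benzyloxy)-3-methoxyphenyl]-2-{[(tert-butyldiphenylsilyl)oxy]methyl}-3-[(triethylsilyl)oxy]propan-1-ol | OC[C@H](CO[Si](c1ccccc1)(c1ccccc1)C(C)(C)C)[C@@H](O[Si](CC)(CC)CC)c1ccc(OCc2ccccc2)c(OC)c1 | intermediate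
26 | (2R,3R)-3-[4-(benzyloxy)-3-methoxyphenyl]-2-{[(tert-butyldiphenylsilyl)oxy]methyl}-3-[(triethylsilyl)oxy]propanal | O=C[C@H](CO[Si](c1ccccc1)(c1ccccc1)C(C)(C)C)[C@@H](O[Si](CC)(CC)CC)c1ccc(OCc2ccccc2)c(OC)c1 | intermediate
27 | tert-butyl{[(2R,3R)-3-[4-(benzyloxy)-3-methoxyphenyl]-2-ethynyl-3-[(triethylsilyl)oxy]propyl]oxy}diphenylsilane | C#C[C@H](CO[Si](c1ccccc1)(c1ccccc1)C(C)(C)C)[C@@H](O[Si](CC)(CC)CC)c1ccc(OCc2ccccc2)c(OC)c1 | intermediate
28 | lithium (3R,4R)-4-[4-(benzyloxy)-3-methoxyphenyl]-3-{[(tert-butyldiphenylsilyl)oxy]methyl}-4-[(triethylsilyl)oxy]but-1-yn-1-olate | [Li+].[O-]C#C[C@H](CO[Si](c1ccccc1)(c1ccccc1)C(C)(C)C)[C@@H](O[Si](CC)(CC)CC)c1ccc(OCc2ccccc2)c(OC)c1 | intermediate (not isolated)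
29 | {[(3R,4R)-4-[4-(benzyloxy)-3-methoxyphenyl]-3-{[(tert-butyldiphenylsilyl)oxy]methyl}-4-[(triethylsilyl)oxy]but-1-yn-1-yl]oxy}tri(propan-2-yl)silane | CC(C)[Si](OC#C[C@H](CO[Si](c1ccccc1)(c1ccccc1)C(C)(C)C)[C@@H](O[Si](CC)(CC)CC)c1ccc(OCc2ccccc2)c(OC)c1)(C(C)C)C(C)C | intermediate
30 | vinylketene from 18: 3-{[oxolan-3-yl]methyl}buta-1,3-dien-1-one carrying the oxolane substituents of 18 | COc1ccc([C@@H]2OC[C@@H](CC(=C)C=C=O)[C@H]2CO[Si](c2ccccc2)(c2ccccc2)C(C)(C)C)cc1OCc1ccccc1 | intermediate (not isolated)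
31 | [2+2] adduct: 2-(side chain of 29)-3-(triisopropylsiloxy)-4-[3-(oxolanyl)prop-1-en-2-yl]cyclobut-2-en-1-one, C4 epimers | COc1ccc([C@@H]2OC[C@@H](CC(=C)C3C(=O)C(=C3O[Si](C(C)C)(C(C)C)C(C)C)[C@H](CO[Si](c3ccccc3)(c3ccccc3)C(C)(C)C)[C@@H](O[Si](CC)(CC)CC)c3ccc(OCc4ccccc4)c(OC)c3)[C@H]2CO[Si](c2ccccc2)(c2ccccc2)C(C)(C)C)cc1OCc1ccccc1 | intermediate (not isolated)
32 | dienylketene: 2-(side chain of 29)-3-(triisopropylsiloxy)-5-(oxolanylmethyl)hexa-1,3,5-trien-1-one | COc1ccc([C@@H]2OC[C@@H](CC(=C)C=C(O[Si](C(C)C)(C(C)C)C(C)C)C(=C=O)[C@H](CO[Si](c3ccccc3)(c3ccccc3)C(C)(C)C)[C@@H](O[Si](CC)(CC)CC)c3ccc(OCc4ccccc4)c(OC)c3)[C@H]2CO[Si](c2ccccc2)(c2ccccc2)C(C)(C)C)cc1OCc1ccccc1 | intermediate (not isolated)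
33 | keto tautomer of 34: 2-(side chain)-3-(triisopropylsiloxy)-5-(oxolanylmethyl)cyclohexa-2,4-dien-1-one | COc1ccc([C@@H]2OC[C@@H](CC3=CC(O[Si](C(C)C)(C(C)C)C(C)C)=C([C@H](CO[Si](c4ccccc4)(c4ccccc4)C(C)(C)C)[C@@H](O[Si](CC)(CC)CC)c4ccc(OCc5ccccc5)c(OC)c4)C(=O)C3)[C@H]2CO[Si](c2ccccc2)(c2ccccc2)C(C)(C)C)cc1OCc1ccccc1 | intermediate (not isolated)
34 | 2-[(1R,2R)-1-[4-(benzyloxy)-3-methoxyphenyl]-3-[(tert-butyldiphenylsilyl)oxy]-1-[(triethylsilyl)oxy]propan-2-yl]-5-{[(3S,4S,5R)-5-[3-(benzyloxy)-4-methoxyphenyl]-4-{[(tert-butyldiphenylsilyl)oxy]methyl}oxolan-3-yl]methyl}-3-{[tri(propan-2-yl)silyl]oxy}phenol | COc1ccc([C@@H]2OC[C@@H](Cc3cc(O[Si](C(C)C)(C(C)C)C(C)C)c(c(O)c3)[C@H](CO[Si](c3ccccc3)(c3ccccc3)C(C)(C)C)[C@@H](O[Si](CC)(CC)CC)c3ccc(OCc4ccccc4)c(OC)c3)[C@H]2CO[Si](c2ccccc2)(c2ccccc2)C(C)(C)C)cc1OCc1ccccc1 | intermediate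
35 | 2-[(1R,2R)-1-[4-(benzyloxy)-3-methoxyphenyl]-3-[(tert-butyldiphenylsilyl)oxy]-1-hydroxypropan-2-yl]-5-{[(3S,4S,5R)-5-[3-(benzyloxy)-4-methoxyphenyl]-4-{[(tert-butyldiphenylsilyl)oxy]methyl}oxolan-3-yl]methyl}-3-{[tri(propan-2-yl)silyl]oxy}phenol | COc1ccc([C@@H]2OC[C@@H](Cc3cc(O[Si](C(C)C)(C(C)C)C(C)C)c(c(O)c3)[C@H](CO[Si](c3ccccc3)(c3ccccc3)C(C)(C)C)[C@@H](O)c3ccc(OCc4ccccc4)c(OC)c3)[C@H]2CO[Si](c2ccccc2)(c2ccccc2)C(C)(C)C)cc1OCc1ccccc1 | intermediate
36 | tert-butyl{[(2S,3R)-2-[4-(benzyloxy)-3-methoxyphenyl]-6-{[(3S,4S,5R)-5-[3-(benzyloxy)-4-methoxyphenyl]-4-{[(tert-butyldiphenylsilyl)oxy]methyl}oxolan-3-yl]methyl}-4-{[tri(propan-2-yl)silyl]oxy}-2,3-dihydro-1-benzofuran-3-yl]methoxy}diphenylsilane | COc1ccc([C@@H]2OC[C@@H](Cc3cc(O[Si](C(C)C)(C(C)C)C(C)C)c4c(c3)O[C@H](c3ccc(OCc5ccccc5)c(OC)c3)[C@H]4CO[Si](c3ccccc3)(c3ccccc3)C(C)(C)C)[C@H]2CO[Si](c2ccccc2)(c2ccccc2)C(C)(C)C)cc1OCc1ccccc1 | intermediate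
37 | (2S,3R)-2-[4-(benzyloxy)-3-methoxyphenyl]-6-{[(3S,4S,5R)-5-[3-(benzyloxy)-4-methoxyphenyl]-4-(hydroxymethyl)oxolan-3-yl]methyl}-3-(hydroxymethyl)-2,3-dihydro-1-benzofuran-4-ol | COc1ccc([C@@H]2OC[C@@H](Cc3cc(O)c4c(c3)O[C@H](c3ccc(OCc5ccccc5)c(OC)c3)[C@H]4CO)[C@H]2CO)cc1OCc1ccccc1 | intermediate
38 | [(2S,3R)-2-[4-(benzyloxy)-3-methoxyphenyl]-6-{[(3S,4S,5R)-5-[3-(benzyloxy)-4-methoxyphenyl]-4-(hydroxymethyl)oxolan-3-yl]methyl}-4-methoxy-2,3-dihydro-1-benzofuran-3-yl]methanol | COc1ccc([C@@H]2OC[C@@H](Cc3cc(OC)c4c(c3)O[C@H](c3ccc(OCc5ccccc5)c(OC)c3)[C@H]4CO)[C@H]2CO)cc1OCc1ccccc1 | intermediate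
39 | [(2S,3R)-2-(4-hydroxy-3-methoxyphenyl)-6-{[(3S,4S,5R)-5-(3-hydroxy-4-methoxyphenyl)-4-(hydroxymethyl)oxolan-3-yl]methyl}-4-methoxy-2,3-dihydro-1-benzofuran-3-yl]methanol | COc1ccc([C@@H]2OC[C@@H](Cc3cc(OC)c4c(c3)O[C@H](c3ccc(O)c(OC)c3)[C@H]4CO)[C@H]2CO)cc1O | target

## Step count and least certain steps

Total: 23 steps. Longest linear sequence: 16 steps (steps 1–10, then 18–23); the siloxyalkyne branch is 7 steps (11–17).

Step 18 (key step). The [2+2] between the vinylketene and the α-branched siloxyalkyne may be slow, so that ketene dimerisation or acylation of the product phenol takes over; at the temperature needed to open the cyclobutenone the siloxyalkyne may also suffer a 1,3-silyl shift. Fallback: generate the same vinylketene 30 at room temperature by photochemical Wolff rearrangement, the second-generation form of this benzannulation.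
- It sets out from 14: α-selective hydroalumination (iBu2AlH, NiCl2(dppp) cat., THF), then N-iodosuccinimide, would give the 2-iodoalkene F1.
- Carbonylative Stille coupling (Pd(PPh3)4, CO, Me4Sn) would give the methyl enone F2.
- Trifluoroacetylation of its lithium enolate (LiN(SiMe3)2, CF3CO2CH2CF3, −78 °C) would give the trifluoroacetyl diketone F3, and diazo transfer with loss of the trifluoroacetyl group (MsN3, Et3N, H2O, MeCN) the diazo enone F4.
- Irradiation of F4 with 29 in CH2Cl2, followed by warming in toluene, would return to the route at 34.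

Step 17. Oxygen transfer to the hindered lithium acetylide may be incomplete, or silylation may occur on carbon to give a silylketene; the product may also be hydrolysed on silica. Fallback: the Kowalski ynolate route from the ester oxidation level, which bypasses 25–27. From 24, MeMgBr in MeOH–CH2Cl2 at 0 °C would give the methyl ester F5. Treatment with LiCHBr2 (CH2Br2, Li(tmp), THF, −78 °C), then LiN(SiMe3)2, then n-BuLi with warming would give the same ynolate by bromine–lithium exchange and 1,2-shift of the stereogenic carbon with retention. TIPSCl would then return to the route at 29.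

Step 16. Methoxide may enolise the α-branched aldehyde, causing epimerisation at C2 or β-elimination of a silyloxy group. Fallback: Corey–Fuchs homologation, in which the aldehyde never meets an alkoxide. From 26, CBr4, PPh3 and 2,6-lutidine in CH2Cl2 at 0 °C would give the dibromoalkene F6; n-BuLi (2 equiv, THF, −78 °C) followed by aqueous NH4Cl would return to the route at 27.

Step 9. The ZnCl2 formed may open or epimerise the benzylic oxolane ether, and the cycloaddition of the ketene to a functionalised alkyne may be slow against ketene oligomerisation. Fallback: a keteniminium [2+2] cycloaddition that needs neither zinc nor dechlorination. From 14, the keteniminium triflate made from N,N-dimethylacetamide, Tf2O and 2,4,6-collidine in ClCH2CH2Cl would give the cyclobutenyl iminium triflate F7. Hydrolysis with aqueous NaHCO3 would return to the route directly at 18, skipping 17.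

Step 20. The activated benzylic alcohol may eliminate towards the stilbene through the benzylic C3–H, or the hindered phenol may react too slowly so that the hydrazide is alkylated instead. Fallback: closure through the other, equivalent oxygen by fluoride-triggered displacement. From 34, MeI and K2CO3 in acetone would give the methyl ether F8, and HF·pyridine the benzylic alcohol F9. Ms2O and iPr2NEt in CH2Cl2 at −78 °C would form the mesylate F10 in the flask. Excess Bu4NF would then release the neighbouring phenoxide, which displaces the mesylate with inversion, and would also remove both primary silyl groups, returning to the route at 38 (35–37 are bypassed).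

## Further compounds

F1 | step 18 | tert-butyl({(2R,3S,4S)-2-[3-(benzyloxy)-4-methoxyphenyl]-4-(2-iodoprop-2-en-1-yl)oxolan-3-yl}methoxy)diphenylsilane | COc1ccc([C@@H]2OC[C@@H](CC(I)=C)[C@H]2CO[Si](c2ccccc2)(c2ccccc2)C(C)(C)C)cc1OCc1ccccc1
F2 | step 18 | 3-{[(3S,4S,5R)-5-[3-(benzyloxy)-4-methoxyphenyl]-4-{[(tert-butyldiphenylsilyl)oxy]methyl}oxolan-3-yl]methyl}but-3-en-2-one | COc1ccc([C@@H]2OC[C@@H](CC(=C)C(C)=O)[C@H]2CO[Si](c2ccccc2)(c2ccccc2)C(C)(C)C)cc1OCc1ccccc1
F3 | step 18 | 5-{[(3S,4S,5R)-5-[3-(benzyloxy)-4-methoxyphenyl]-4-{[(tert-butyldiphenylsilyl)oxy]methyl}oxolan-3-yl]methyl}-1,1,1-trifluorohex-5-ene-2,4-dione | COc1ccc([C@@H]2OC[C@@H](CC(=C)C(=O)CC(=O)C(F)(F)F)[C@H]2CO[Si](c2ccccc2)(c2ccccc2)C(C)(C)C)cc1OCc1ccccc1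
F4 | step 18 | 3-{[(3S,4S,5R)-5-[3-(benzyloxy)-4-methoxyphenyl]-4-{[(tert-butyldiphenylsilyl)oxy]methyl}oxolan-3-yl]methyl}-1-diazobut-3-en-2-one | COc1ccc([C@@H]2OC[C@@H](CC(=C)C(=O)C=[N+]=[N-])[C@H]2CO[Si](c2ccccc2)(c2ccccc2)C(C)(C)C)cc1OCc1ccccc1
F5 | step 17 | methyl (2R,3R)-3-[4-(benzyloxy)-3-methoxyphenyl]-2-{[(tert-butyldiphenylsilyl)oxy]methyl}-3-[(triethylsilyl)oxy]propanoate | COC(=O)[C@H](CO[Si](c1ccccc1)(c1ccccc1)C(C)(C)C)[C@@H](O[Si](CC)(CC)CC)c1ccc(OCc2ccccc2)c(OC)c1
F6 | step 16 | {[(1R,2R)-1-[4-(benzyloxy)-3-methoxyphenyl]-4,4-dibromo-2-{[(tert-butyldiphenylsilyl)oxy]methyl}but-3-en-1-yl]oxy}triethylsilane | BrC(Br)=C[C@H](CO[Si](c1ccccc1)(c1ccccc1)C(C)(C)C)[C@@H](O[Si](CC)(CC)CC)c1ccc(OCc2ccccc2)c(OC)c1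
F7 | step 9 | N-(3-{[(3S,4S,5R)-5-[3-(benzyloxy)-4-methoxyphenyl]-4-{[(tert-butyldiphenylsilyl)oxy]methyl}oxolan-3-yl]methyl}cyclobut-2-en-1-ylidene)-N-methylmethanaminium trifluoromethanesulfonate | COc1ccc([C@@H]2OC[C@@H](CC3=CC(=[N+](C)C)C3)[C@H]2CO[Si](c2ccccc2)(c2ccccc2)C(C)(C)C)cc1OCc1ccccc1.[O-]S(=O)(=O)C(F)(F)F
F8 | step 20 | O-methyl ether of 34 at the free phenol | COc1ccc([C@@H]2OC[C@@H](Cc3cc(O[Si](C(C)C)(C(C)C)C(C)C)c(c(OC)c3)[C@H](CO[Si](c3ccccc3)(c3ccccc3)C(C)(C)C)[C@@H](O[Si](CC)(CC)CC)c3ccc(OCc4ccccc4)c(OC)c3)[C@H]2CO[Si](c2ccccc2)(c2ccccc2)C(C)(C)C)cc1OCc1ccccc1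
F9 | step 20 | (1R,2R)-1-[4-(benzyloxy)-3-methoxyphenyl]-3-[(tert-butyldiphenylsilyl)oxy]-2-[4-{[(3S,4S,5R)-5-[3-(benzyloxy)-4-methoxyphenyl]-4-{[(tert-butyldiphenylsilyl)oxy]methyl}oxolan-3-yl]methyl}-2-methoxy-6-{[tri(propan-2-yl)silyl]oxy}phenyl]propan-1-ol | COc1ccc([C@@H]2OC[C@@H](Cc3cc(O[Si](C(C)C)(C(C)C)C(C)C)c(c(OC)c3)[C@H](CO[Si](c3ccccc3)(c3ccccc3)C(C)(C)C)[C@@H](O)c3ccc(OCc4ccccc4)c(OC)c3)[C@H]2CO[Si](c2ccccc2)(c2ccccc2)C(C)(C)C)cc1OCc1ccccc1
F10 | step 20 | methanesulfonate of F9 at the benzylic hydroxyl | COc1ccc([C@@H]2OC[C@@H](Cc3cc(O[Si](C(C)C)(C(C)C)C(C)C)c(c(OC)c3)[C@H](CO[Si](c3ccccc3)(c3ccccc3)C(C)(C)C)[C@@H](OS(C)(=O)=O)c3ccc(OCc4ccccc4)c(OC)c3)[C@H]2CO[Si](c2ccccc2)(c2ccccc2)C(C)(C)C)cc1OCc1ccccc1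
A1 | alternative 1 | trans-3-{[3-(benzyloxy)-4-methoxyphenyl](hydroxy)methyl}-4-{2-[(2S,3R)-2-[4-(benzyloxy)-3-methoxyphenyl]-3-{[(tert-butyldimethylsilyl)oxy]methyl}-4-methoxy-2,3-dihydro-1-benzofuran-6-yl]-1,3-dithian-2-yl}-5-[(1S,2R,5S)-menthyloxy]oxolan-2-one, carbinol epimers | O1[C@H](O[C@H]2C[C@@H](C)CC[C@@H]2C(C)C)[C@@H](C2(SCCCS2)c2cc(OC)c3c(c2)O[C@H](c2ccc(OCc4ccccc4)c(OC)c2)[C@H]3CO[Si](C)(C)C(C)(C)C)[C@H](C(O)c2ccc(OC)c(OCc3ccccc3)c2)C1=O
A2 | alternative 1 | (5S)-5-{[(1S,2R,5S)-5-methyl-2-(propan-2-yl)cyclohexyl]oxy}furan-2(5H)-one | O1[C@H](O[C@H]2C[C@@H](C)CC[C@@H]2C(C)C)C=CC1=O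
A3 | alternative 1 | 2-[(2S,3R)-2-[4-(benzyloxy)-3-methoxyphenyl]-3-{[(tert-butyldimethylsilyl)oxy]methyl}-4-methoxy-2,3-dihydro-1-benzofuran-6-yl]-1,3-dithiane | S1CCCSC1c1cc(OC)c2c(c1)O[C@H](c1ccc(OCc3ccccc3)c(OC)c1)[C@H]2CO[Si](C)(C)C(C)(C)C
A4 | alternative 2 | methyl (2S,3S)-2-[4-(benzyloxy)-3-methoxyphenyl]-6-bromo-4-methoxy-2,3-dihydro-1-benzofuran-3-carboxylate (trans) | Brc1cc(OC)c2c(c1)O[C@H](c1ccc(OCc3ccccc3)c(OC)c1)[C@H]2C(=O)OC
A5 | alternative 2 | methyl 2-(2-{[4-(benzyloxy)-3-methoxyphenyl]methoxy}-4-bromo-6-methoxyphenyl)-2-diazoacetate | COC(=O)C(=[N+]=[N-])c1c(OC)cc(Br)cc1OCc1ccc(OCc2ccccc2)c(OC)c1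
A6 | alternative 2 | methyl (2S,3R)-2-[4-(benzyloxy)-3-methoxyphenyl]-6-bromo-4-methoxy-2,3-dihydro-1-benzofuran-3-carboxylate (cis) | Brc1cc(OC)c2c(c1)O[C@H](c1ccc(OCc3ccccc3)c(OC)c1)[C@@H]2C(=O)OC
A7 | alternative 3 | 39 with benzyl ethers on both phenols and tert-butyldimethylsilyl ethers on both primary alcohols | COc1ccc([C@@H]2OC[C@@H](Cc3cc(OC)c4c(c3)O[C@H](c3ccc(OCc5ccccc5)c(OC)c3)[C@H]4CO[Si](C)(C)C(C)(C)C)[C@H]2CO[Si](C)(C)C(C)(C)C)cc1OCc1ccccc1
A8 | alternative 3 | {[(3S)-3-[3-(benzyloxy)-4-methoxyphenyl]-2-iodo-3-(prop-2-en-1-yloxy)propyl]oxy}(tert-butyl)dimethylsilane, either C2 epimer | COc1ccc([C@H](OCC=C)C(I)CO[Si](C)(C)C(C)(C)C)cc1OCc1ccccc1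
A9 | alternative 3 | bromido{(2S,3R)-2-[4-(benzyloxy)-3-methoxyphenyl]-3-{[(tert-butyldimethylsilyl)oxy]methyl}-4-methoxy-2,3-dihydro-1-benzofuran-6-yl}zinc | Br[Zn]c1cc(OC)c2c(c1)O[C@H](c1ccc(OCc3ccccc3)c(OC)c1)[C@H]2CO[Si](C)(C)C(C)(C)C
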